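The cycloheptene ring is read as a cyclopentane-1,3-dione (C8a, C8, C5, C4, C3a; cyclohepta[b]furan numbering) into which the C7–C6 alkene has been inserted. An intramolecular enone–alkene [2+2] photocycloaddition of a 3-alkoxycyclopentenone forms C8–C7 and C5–C6 at once; its alkoxy group is the side chain itself, tethered through the future acetoxy oxygen on C3′, so the Sharpless-derived carbinol C1′ sits in the forming tetrahydropyran and controls C6 and C7. Acid-triggered De Mayo opening of the C8–C5 cyclobutane bond then gives the seven-membered ring; the bicyclic photoadduct also relays configuration to C3a and, through it, to C8a.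

Key step: step 5

Remark: ring atoms are numbered as in the target (O1, C2 lactone carbonyl, C3 methylidene carbon, C3a, C4 alkene CH, C5 methyl-bearing alkene carbon, C6, C7 CHMe, C8 CH2, C8a OCH; side chain on C6 is C1′ angelate, C2′, C3′ acetate); intermediates keep these numbers. The ketal carbon C5 of 10–15 is taken as an inconsequential mixture of epimers.

Step 1
Reactants: 1 (2E,4E)-hexa-2,4-dien-1-ol
Product: 2 [(2R,3R)-3-[(1E)-prop-1-en-1-yl]oxiran-2-yl]methanol
Conditions: Ti(OiPr)4 (10 mol %), D-(−)-diethyl tartrate (12 mol %), t-BuOOH (anhydrous, decane), 4 Å molecular sieves, CH2Cl2, −20 °C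
Reagents that add atoms: tert-butyl hydroperoxide, CC(C)(C)OO
Why: Sharpless asymmetric epoxidation; the titanium tartrate catalyst binds the allylic alcohol, so only the proximal alkene should react, and D-(−)-diethyl tartrate should set the 2R,3R configuration (the epoxide carbon next to the propenyl group becomes C1′, the one stereocentre set by catalysis).

Step 2
Reactants: 2 epoxy alcohol
Product: 3 (3S,4E)-hex-4-ene-1,3-diol
Conditions: NaAlH2(OCH2CH2OMe)2 (Red-Al), THF, −20 → 0 °C
Reagents that add atoms: none
Why: Hydroxyl-directed Red-Al opening of a 2,3-epoxy alcohol; the alkoxyaluminate should deliver hydride intramolecularly to C2, and the allylic C–O bond is untouched, so the carbinol keeps its configuration (now descriptor S).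

Step 3
Reactants: 3 (3S,4E)-hex-4-ene-1,3-diol; 4 cyclopentane-1,3-dione
Product: 5 3-{[(3S,4E)-3-hydroxyhex-4-en-1-yl]oxy}cyclopent-2-en-1-one
Conditions: PPh3, DIAD, THF, 0 °C → rt
Reagents that add atoms: none
Why: Mitsunobu O-alkylation of the acidic 1,3-dione enol gives the vinylogous ester; the primary hydroxyl should be activated much faster than the hindered secondary allylic one, and no stereocentre is involved.

Step 4
Reactants: 5 hydroxy vinylogous ester
Product: 6 3-{[(3S,4E)-3-(triisopropylsilyloxy)hex-4-en-1-yl]oxy}cyclopent-2-en-1-one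
Conditions: iPr3SiOTf, 2,6-lutidine, CH2Cl2, −78 → 0 °C
Reagents that add atoms: triisopropylsilyl triflate, CC(C)[Si](OS(=O)(=O)C(F)(F)F)(C(C)C)C(C)C
Why: Standard silyl triflate protection of a secondary alcohol; the bulky, non-absorbing TIPS group should survive the later acid and base steps and reinforce the equatorial preference used in step 5.

Step 5
Reactants: 6 TIPS-protected photosubstrate
Product: 7 tricyclic photoadduct
Conditions: hν (medium-pressure Hg lamp, Pyrex filter, λ > 300 nm), degassed MeCN (0.01 M), 0 °C
Reagents that add atoms: none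
Why: Excitation of the vinylogous ester and intersystem crossing should give the triplet enone, whose alkoxy-bearing β-carbon C5 adds 6-exo to the proximal alkene carbon C6 through a chair-like transition state, after which spin inversion of the 1,4-biradical and coupling of the α-carbon C8 with the CHMe radical C7 close the cyclobutane. The closest known reaction type is the intramolecular enone–alkene [2+2] photocycloaddition of 3-(alkenyloxy)enones, the first half of an intramolecular De Mayo reaction. The tetrahydropyran closes in the 6-exo-trig (straight) mode and the cyclobutane by 1,4-biradical recombination, necessarily cis-fused to both the cyclopentanone and the tetrahydropyran. C6 is controlled by C1′, whose silyloxy group and the alkene both sit equatorial in the chair (silyloxy trans to the new C6–C7 ring bond); C7 is set in the closure, where the methyl should turn away from the silyloxy-bearing C1′ toward the flat carbonyl side, and since alkene geometry is erased in the biradical, E and Z material converge; C5 and C8 are flattened later. The step needs straight rather than crossed regiochemistry, secured by the four-atom tether (six-membered ring against seven or eight), and facial control, secured by the single carbinol centre in the tether.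

Step 6
Reactants: 7 tricyclic photoadduct; 8 methyl bromoacetate
Product: 9 C3a-alkylated photoadduct
Conditions: LiN(iPr)2, THF, −78 °C; then 8, DMPU, −78 → −30 °C
Reagents that add atoms: none
Why: Kinetic deprotonation should occur at the unhindered C3a methylene, and enolate alkylation (SN2) should take place on the convex face of the bicyclo[3.2.0]heptanone, anti to the cyclobutane, which places the acetate arm cis to the C1′-bearing branch on C6 as the target requires.

Step 7
Reactants: 9 C3a-alkylated photoadduct
Product: 10 keto ketal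
Conditions: TfOH (10 mol %), MeOH (20 equiv), CH2Cl2, −40 → 0 °C; then Et3N
Reagents that add atoms: methanol, CO
Why: Acid-catalysed De Mayo-type retro-aldol (push–pull) fragmentation of the vicinal donor–acceptor cyclobutane; protonation of the ketone should let the ring oxygen expel the strained C8–C5 bond, methanol traps the cyclic oxocarbenium ion as the mixed ketal and the enol gives the C8 methylene, with no carbocycle stereocentre touched.

Step 8
Reactants: 10 keto ketal
Product: 12 lactone ketal, via cis-hydroxy ester 11 (not isolated)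
Conditions: LiBH(s-Bu)3, THF, −78 → 0 °C; then AcOH, rt
Reagents that add atoms: none
Why: Bulky hydride reduction of the 2-substituted cycloheptanone should occur anti to the C3a acetate arm, and the cis alkoxide should close onto the methyl ester to the cis-fused γ-lactone, which sets C8a.

Step 9
Reactants: 12 lactone ketal
Product: 15 α-methylene lactone ketal, via Mannich base 13 (not isolated), via methiodide 14 (not isolated)
Conditions: LiN(iPr)2, THF, −78 °C; CH2=NMe2+ I−, −78 °C → rt; then MeI, MeOH; then NaHCO3 (aq.), CH2Cl2
Reagents that add atoms: N,N-dimethylmethyleneiminium iodide (Eschenmoser's salt), C=[N+](C)C.[I-]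
Why: Lactone enolate Mannich reaction, N-methylation and β-elimination is the standard α-methylenation of γ-butyrolactones, and the ketal and silyl ether are inert to these reagents.

Step 10
Reactants: 15 α-methylene lactone ketal
Product: 16 hydroxy ketone
Conditions: 1 M HCl, THF, rt
Reagents that add atoms: water, O
Why: Acid hydrolysis of the mixed cyclic ketal should release the C5 ketone and the C3′ hydroxyl; C6, now α to the ketone, already has the more stable trans relationship to the C7 methyl.

Step 11
Reactants: 16 hydroxy ketone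
Product: 17 keto acetate
Conditions: Ac2O, pyridine, DMAP (cat.), CH2Cl2, 0 °C → rt
Reagents that add atoms: acetic anhydride, CC(=O)OC(C)=O
Why: Acetylation of the primary alcohol, which also drains any cyclic hemiketal through the open hydroxy ketone.

Step 12
Reactants: 17 keto acetate
Product: 18 enol triflate
Conditions: KN(SiMe3)2 (1.05 equiv), THF, −78 °C; then PhNTf2, −78 → −30 °C
Reagents that add atoms: N-phenylbis(trifluoromethanesulfonimide), O=S(=O)(N(c1ccccc1)S(=O)(=O)C(F)(F)F)C(F)(F)F
Why: Kinetic enolisation with the hindered potassium amide should remove a proton from the C4 methylene and not from the hindered C6 methine, and O-triflation fixes the C4=C5 position; the ketone α-proton is much more acidic than those of the acetate or the methylene lactone.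

Step 13
Reactants: 18 enol triflate
Product: 19 C5-methyl silyl ether
Conditions: Me2Zn (2 equiv), Pd(PPh3)4 (5 mol %), THF, 0 °C → rt
Reagents that add atoms: dimethylzinc, C[Zn]C
Why: Negishi cross-coupling of the enol triflate should install the C5 methyl without moving the alkene, and organozinc reagents tolerate the acetate and the α-methylene lactone.

Step 14
Reactants: 19 C5-methyl silyl ether
Product: 20 C1′ alcohol
Conditions: HF·pyridine, pyridine/THF, 0 °C → rt
Reagents that add atoms: none
Why: Fluoride cleavage of the silyl ether under buffered, non-basic conditions that should leave the acetate and the Michael-acceptor lactone untouched.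

Step 15
Reactants: 20 C1′ alcohol; 21 angelic acid
Product: 23 target CNP0163960.1, via mixed anhydride 22 (not isolated)
Conditions: 21, 2,4,6-trichlorobenzoyl chloride, Et3N, toluene, rt; then 20, 80 °C
Reagents that add atoms: none
Why: Yamaguchi esterification through the mixed anhydride, run without a nucleophilic catalyst, should acylate the hindered secondary alcohol while keeping Z to E isomerisation to the tiglate low.

Compound list
1 | (2E,4E)-hexa-2,4-dien-1-ol | C/C=C/C=C/CO | starting material
2 | [(2R,3R)-3-[(1E)-prop-1-en-1-yl]oxiran-2-yl]methanol | C/C=C/[C@H]1O[C@@H]1CO | intermediate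
3 | (3S,4E)-hex-4-ene-1,3-diol | C/C=C/[C@@H](O)CCO | intermediate
4 | cyclopentane-1,3-dione | O=C1CCC(=O)C1 | starting material
5 | 3-{[(3S,4E)-3-hydroxyhex-4-en-1-yl]oxy}cyclopent-2-en-1-one | C/C=C/[C@@H](O)CCOC1=CC(=O)CC1 | intermediate
6 | 3-{[(3S,4E)-3-(triisopropylsilyloxy)hex-4-en-1-yl]oxy}cyclopent-2-en-1-one | C/C=C/[C@H](CCOC1=CC(=O)CC1)O[Si](C(C)C)(C(C)C)C(C)C | intermediate
7 | (1S,5S,6S,7R,8S)-6-methyl-8-(triisopropylsilyloxy)-11-oxatricyclo[5.4.0.0(1,5)]undecan-4-one: cyclobutane C8–C7–C6–C5 cis-fused at C8–C5 to the cyclopentanone and at C5–C6 to the tetrahydropyran; C7 methyl trans to C1′ on the cyclobutane; OTIPS trans to C7 on the tetrahydropyran | C[C@H]1[C@@H]2[C@@H](O[Si](C(C)C)(C(C)C)C(C)C)CCO[C@@]23CCC(=O)[C@@H]13 | intermediate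
8 | methyl bromoacetate | COC(=O)CBr | starting material
9 | methyl 2-[(1S,3R,5S,6S,7R,8S)-6-methyl-4-oxo-8-(triisopropylsilyloxy)-11-oxatricyclo[5.4.0.0(1,5)]undecan-3-yl]acetate: 7 with the CH2CO2Me arm on C3a, on the convex face | C[C@H]1[C@@H]2[C@@H](O[Si](C(C)C)(C(C)C)C(C)C)CCO[C@@]23C[C@H](CC(=O)OC)C(=O)[C@@H]13 | intermediate
10 | keto ketal: cycloheptanone (C8a ketone, C8 methylene) with the CH2CO2Me arm on C3a and the C7 methyl; C5 is a mixed methyl ketal closed through O3′ (2-methoxytetrahydropyran fused at C5–C6, OTIPS on C1′); epimers at C5 | C[C@@H]1CC(=O)[C@@H](CC(=O)OC)CC2(OC)OCC[C@H](O[Si](C(C)C)(C(C)C)C(C)C)[C@@H]12 | intermediate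
11 | cis-hydroxy ester: 10 with the C8a ketone reduced to the alcohol cis to the C3a arm (not isolated) | C[C@@H]1C[C@@H](O)[C@@H](CC(=O)OC)CC2(OC)OCC[C@H](O[Si](C(C)C)(C(C)C)C(C)C)[C@@H]12 | intermediate
12 | lactone ketal: cis-fused γ-lactone (O1–C2–C3–C3a–C8a) on the ketal-protected cycloheptane of 10 | C[C@@H]1C[C@H]2OC(=O)C[C@H]2CC3(OC)OCC[C@H](O[Si](C(C)C)(C(C)C)C(C)C)[C@@H]13 | intermediate
13 | Mannich base: 12 with CH2NMe2 on C3 (epimers at C3; not isolated) | C[C@@H]1C[C@H]2OC(=O)C(CN(C)C)[C@H]2CC3(OC)OCC[C@H](O[Si](C(C)C)(C(C)C)C(C)C)[C@@H]13 | intermediate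
14 | methiodide: trimethylammonium iodide of 13 (not isolated) | C[C@@H]1C[C@H]2OC(=O)C(C[N+](C)(C)C)[C@H]2CC3(OC)OCC[C@H](O[Si](C(C)C)(C(C)C)C(C)C)[C@@H]13.[I-] | intermediate
15 | α-methylene lactone ketal: 12 with the exocyclic methylidene on C3 | C[C@@H]1C[C@H]2OC(=O)C(=C)[C@H]2CC3(OC)OCC[C@H](O[Si](C(C)C)(C(C)C)C(C)C)[C@@H]13 | intermediate
16 | hydroxy ketone: 6-[(1S)-3-hydroxy-1-(triisopropylsilyloxy)propyl]-7-methyl-3-methylidene-octahydrocyclohepta[b]furan-2,5-dione; ring configurations as in the target | C[C@@H]1C[C@H]2OC(=O)C(=C)[C@H]2CC(=O)[C@H]1[C@H](CCO)O[Si](C(C)C)(C(C)C)C(C)C | intermediate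
17 | keto acetate: 3′-O-acetate of 16 | C[C@@H]1C[C@H]2OC(=O)C(=C)[C@H]2CC(=O)[C@H]1[C@H](CCOC(C)=O)O[Si](C(C)C)(C(C)C)C(C)C | intermediate
18 | enol triflate: C4=C5 enol trifluoromethanesulfonate of 17 | C[C@@H]1C[C@H]2OC(=O)C(=C)[C@H]2C=C(OS(=O)(=O)C(F)(F)F)[C@H]1[C@H](CCOC(C)=O)O[Si](C(C)C)(C(C)C)C(C)C | intermediate
19 | (3aR,6S,7R,8aR)-6-[(1S)-3-acetoxy-1-(triisopropylsilyloxy)propyl]-5,7-dimethyl-3-methylidene-3,3a,6,7,8,8a-hexahydro-2H-cyclohepta[b]furan-2-one | C[C@@H]1C[C@H]2OC(=O)C(=C)[C@H]2C=C(C)[C@H]1[C@H](CCOC(C)=O)O[Si](C(C)C)(C(C)C)C(C)C | intermediate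
20 | (3aR,6S,7R,8aR)-6-[(1S)-3-acetoxy-1-hydroxypropyl]-5,7-dimethyl-3-methylidene-3,3a,6,7,8,8a-hexahydro-2H-cyclohepta[b]furan-2-one | C[C@@H]1C[C@H]2OC(=O)C(=C)[C@H]2C=C(C)[C@H]1[C@H](CCOC(C)=O)O | intermediate
21 | angelic acid, (2Z)-2-methylbut-2-enoic acid | C/C=C(/C)C(=O)O | starting material
22 | mixed anhydride of angelic acid and 2,4,6-trichlorobenzoic acid (not isolated) | C/C=C(/C)C(=O)OC(=O)c1c(Cl)cc(Cl)cc1Cl | intermediate
23 | CNP0163960.1, (1S)-3-acetoxy-1-[(3aR,6S,7R,8aR)-5,7-dimethyl-3-methylidene-2-oxo-3,3a,6,7,8,8a-hexahydro-2H-cyclohepta[b]furan-6-yl]propyl (2Z)-2-methylbut-2-enoate | C=C1C(=O)O[C@@H]2C[C@@H](C)[C@H]([C@H](CCOC(C)=O)OC(=O)/C(C)=C\C)C(C)=C[C@H]12 | target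

Total step count: 15. Longest linear sequence: 15 steps (from 1; compounds 4, 8 and 21 are bought).

Steps most likely to fail

Step 5. After the first C5–C6 bond the methyl-bearing radical may close with poor facial discrimination, or the six-membered tether may lose out to hydrogen abstraction, so that C7 is not secured. The fallback sets out from 6 and comes back at 10; it takes the methyl group out of the photochemical event and sets it later by conjugate addition. Ethenolysis of the propenyl group of 6 (second-generation Grubbs catalyst, ethylene, CH2Cl2) should give the vinyl ether F1. Irradiation as in step 5 should give the nor-methyl photoadduct F2, in which no stereocentre is made at C7. Alkylation as in step 6 gives the keto ester F3, and acid/methanol opening as in step 7 gives the nor-methyl keto ketal F4. Kinetic enolisation toward the C8 methylene (LiN(iPr)2, Me3SiCl, THF, −78 °C) gives the silyl enol ether F5, and Saegusa oxidation (Pd(OAc)2, MeCN) gives the C7=C8 enone F6. Me2CuLi (Et2O, −78 °C) should then add to C7 anti to the C6 substituent and give 10.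

Step 7. The acid-induced heterolysis of the cyclobutane may be slow compared with enolisation at C3a or loss of the silyl ether. The fallback sets out from 9 and comes back at 10; it replaces the push–pull opening by ether cleavage and a classical cyclobutanol retro-aldol. Dimethylboron bromide (Me2BBr, CH2Cl2, −78 °C) should open the tetrahydropyran by bromide attack at the primary carbon C3′. The tertiary cyclobutanol set free on bicarbonate work-up should undergo the De Mayo retro-aldol by itself and give the bromo diketone F7. AgOTf in MeOH with 2,6-di-tert-butylpyridine should then let the C5 carbonyl oxygen displace bromide, and methanol traps the oxocarbenium ion to give 10.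

Step 15. The angeloyl unit may isomerise from Z to E (tiglate) during activation, or acylation of the hindered carbinol may stall. The fallback sets out from 20 and comes back at 23; it builds the Z alkene on the molecule. Esterification of 20 with 2-[bis(2,2,2-trifluoroethoxy)phosphoryl]propanoic acid (DCC, DMAP, CH2Cl2) gives the phosphonate ester F8. Still–Gennari olefination (KN(SiMe3)2, 18-crown-6, THF, −78 °C, then acetaldehyde) should give the Z-trisubstituted enoate 23; the phosphonate α-proton is by far the most acidic in the molecule.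

Further compounds
F1 | step 5 | 3-{[(3S)-3-(triisopropylsilyloxy)pent-4-en-1-yl]oxy}cyclopent-2-en-1-one | C=C[C@H](CCOC1=CC(=O)CC1)O[Si](C(C)C)(C(C)C)C(C)C
F2 | step 5 | nor-methyl photoadduct (7 without the C7 methyl) | C1[C@@H]2[C@@H](O[Si](C(C)C)(C(C)C)C(C)C)CCO[C@@]23CCC(=O)[C@@H]13
F3 | step 5 | nor-methyl keto ester (9 without the C7 methyl) | C1[C@@H]2[C@@H](O[Si](C(C)C)(C(C)C)C(C)C)CCO[C@@]23C[C@H](CC(=O)OC)C(=O)[C@@H]13
F4 | step 5 | nor-methyl keto ketal (10 without the C7 methyl) | C1CC(=O)[C@@H](CC(=O)OC)CC2(OC)OCC[C@H](O[Si](C(C)C)(C(C)C)C(C)C)[C@@H]12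
F5 | step 5 | C8a=C8 trimethylsilyl enol ether of F4 | C1C=C(O[Si](C)(C)C)[C@@H](CC(=O)OC)CC2(OC)OCC[C@H](O[Si](C(C)C)(C(C)C)C(C)C)[C@@H]12
F6 | step 5 | C7=C8 enone of F4 | C1=CC(=O)[C@@H](CC(=O)OC)CC2(OC)OCC[C@H](O[Si](C(C)C)(C(C)C)C(C)C)[C@@H]12
F7 | step 7 | bromo diketone: cycloheptane-1,4-dione (C8a, C5) with the C3a acetate arm, C7 methyl and (1S)-3-bromo-1-(triisopropylsilyloxy)propyl on C6 | C[C@@H]1CC(=O)[C@@H](CC(=O)OC)CC(=O)[C@H]1[C@H](CCBr)O[Si](C(C)C)(C(C)C)C(C)C
F8 | step 15 | 2-[bis(2,2,2-trifluoroethoxy)phosphoryl]propanoate of 20 | C[C@@H]1C[C@H]2OC(=O)C(=C)[C@H]2C=C(C)[C@H]1[C@H](CCOC(C)=O)OC(=O)C(C)P(=O)(OCC(F)(F)F)OCC(F)(F)F
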